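**Strategy**

Ring A of the eudesmane (C1–C2–C3–C4–C5–C10) holds an unfunctionalised ethano unit, C2–C3, between C1 (a methylene on the quaternary C10) and the oxygenated C4. The arc C1–C10–C5–C4 is therefore preassembled as a cyclobutanone (C4 = carbonyl) fused to ring B, made from (R)-α-terpineol by dichloroketene [2+2] addition, and ethylene is inserted into its C4–C1 bond by rhodium-catalysed C–C activation. This two-carbon ring expansion makes ring A in one operation. The C4 ketone is then turned, via the exocyclic alkene and its α-epoxide, into the 4α tertiary alcohol, which is O-arylated and built up to the magnolol unit.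

Key step: step 4

**Remarks on the chemistry**

- Eudesmane numbering is used for all bicyclic compounds: C10 carries the angular methyl, C5 is the ring-fusion CH, C7 carries the side chain, C11 is the carbinol carbon, C15 is the methyl on C4.
- (R)-(+)-α-Terpineol of high enantiomeric purity is assumed to be commercially available. It supplies C7, and every other stereocentre is set relative to it.

**Route**

Step 1
Reactants: 1 (R)-(+)-α-terpineol
Product: 2 (R)-α-terpineol triethylsilyl ether
Conditions: TESOTf, 2,6-lutidine, CH2Cl2, −78 → 0 °C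
Reagents that add atoms: triethylsilyl triflate, CC[Si](CC)(CC)OS(=O)(=O)C(F)(F)F
Why: Silyl triflate/lutidine silylation of the hindered tertiary carbinol; the O-11 TES ether keeps the alcohol from acylation in step 2 and later distinguishes it from the C4 alcohol, and C7 is untouched.

Step 2
Reactants: 2 (R)-α-terpineol triethylsilyl ether; 3 trichloroacetyl chloride
Product: 5 dichlorocyclobutanone (cis-fused; C1 and C4 α; C10 methyl β), via dichloroketene 4 (not isolated)
Conditions: Zn–Cu, Et2O/DME, rt, ultrasound
Reagents that add atoms: trichloroacetyl chloride (3), ClC(Cl)(Cl)C(Cl)=O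
Why: Ketene–alkene [2+2] cycloaddition (dichloroketene from Zn dechlorination of 3): the ketene carbonyl carbon bonds to the less substituted alkene carbon C5 and CCl2 to the tertiary C10, the four-membered ring is necessarily cis-fused, and the leading C4–C5 bond is expected to form axially on the half-chair with the C7 side chain equatorial, that is on the face anti to it, which sets C10 (methyl β) and, provisionally, C5.

Step 3
Reactants: 5 dichlorocyclobutanone
Product: 6 cyclobutanone (cis-fused; C4 = carbonyl on C5; C1 = CH2 on C10)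
Conditions: Zn, NH4Cl, MeOH, rt
Reagents that add atoms: none
Why: Reductive dehalogenation of the α,α-dichloroketone through its zinc enolate under buffered conditions that leave the cyclobutanone, the silyl ether and all stereocentres intact.

Step 4
Reactants: 6 cyclobutanone; 7 ethylene
Product: 10 trans-fused 11-(triethylsilyloxy)-15-nor-5α-eudesman-4-one, via ketimine 8 (not isolated), via cis-fused decalone 9 (not isolated)
Conditions: [Rh(C2H4)2Cl]2 (5 mol %), IMes (10 mol %), 2-amino-3-picoline (1 equiv), C2H4 (7 bar), THF, 130 °C; aq. NH4Cl; then NaOMe, MeOH, rt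
Reagents that add atoms: ethylene (7), C=C; water (imine hydrolysis), O
Why: Condensation of 6 with 2-amino-3-picoline gives ketimine 8, whose pyridine nitrogen guides Rh(I) into the C4–C1 bond (oxidative addition to a five-membered alkyl–iminoacyl rhodacycle); ethylene inserts into the Rh–C1 bond, C3–C4 reductive elimination and imine hydrolysis give the cyclohexanone, so C1–C2 and C3–C4 are both made in one catalytic cycle. The closest known reactions are the Rh/aminopyridine "cut-and-sew" carboacylation of cyclobutanones with tethered olefins and the two-carbon ring expansion of 1-indanones with ethylene under the same catalyst system. Ring A is closed as a formal [4+2] (the C4–C1 σ-bond plus the ethylene π-bond), the six-membered ring arising by reductive elimination from a seven-membered rhodacycle. No stereocentre is created: C7 and C10 pass through unchanged, and C5 of the first-formed cis-fused ketone 9 is epimerised by NaOMe to the thermodynamically preferred trans-decalone 10 (H-5 α, anti to the C10 methyl). The step needs site selectivity (C4–C1 over C4–C5) and insertion over decarbonylation or β-hydride elimination: the imine places the pyridyl group syn to the unhindered C1 methylene, the iminoacyl ligand cannot extrude CO, and C1 is neopentyl (C10 quaternary), so the first rhodacycle has no β-hydrogen on that side.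

Step 5
Reactants: 10 trans-fused 15-nor-eudesman-4-one
Product: 11 β-eudesmol triethylsilyl ether
Conditions: Ph3PCH3Br, KOt-Bu, toluene, 90 °C
Reagents that add atoms: methylenetriphenylphosphorane (from methyltriphenylphosphonium bromide and KOt-Bu), C=P(c1ccccc1)(c1ccccc1)c1ccccc1
Why: Wittig methylenation with the ylide at elevated temperature, the usual answer to hindered decalones; the base can only return C5 to the trans-fusion already in place.

Step 6
Reactants: 11 β-eudesmol triethylsilyl ether
Product: 12 4α,15-epoxy-11-(triethylsilyloxy)eudesmane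
Conditions: mCPBA, NaHCO3, CH2Cl2, 0 °C
Reagents that add atoms: mCPBA, OOC(=O)c1cccc(Cl)c1
Why: Prilezhaev epoxidation: the β face of the exocyclic alkene is screened by the 1,3-diaxial C10 methyl, so the peracid should add from the α (equatorial) side and place the oxygen α at C4.

Step 7
Reactants: 12 4α,15-epoxide
Product: 13 11-O-triethylsilylcryptomeridiol (4α-OH; 4β-methyl)
Conditions: LiAlH4, THF, 0 °C → rt
Reagents that add atoms: none
Why: Hydride opens the spiro-epoxide by SN2 attack at the primary C15, so the C4–O bond and its α configuration are kept and C15 becomes the β (axial) methyl.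

Step 8
Reactants: 14 2-bromo-4-chloro-1-iodobenzene; 15 1,3,5-trimethoxybenzene
Product: 17 (2-bromo-4-chlorophenyl)(2,4,6-trimethoxyphenyl)iodonium tosylate, via hydroxy(tosyloxy)iodoarene 16 (not isolated)
Conditions: mCPBA, TsOH·H2O, MeCN, 77 °C; then 15, rt
Reagents that add atoms: p-toluenesulfonic acid, Cc1ccc(S(=O)(=O)O)cc1; 1,3,5-trimethoxybenzene (15), COc1cc(OC)cc(OC)c1
Why: One-pot oxidation of the aryl iodide to the hydroxy(tosyloxy)iodane and electrophilic aromatic substitution of the very electron-rich trimethoxybenzene gives the unsymmetrical diaryliodonium salt with a non-transferable trimethoxyphenyl group.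

Step 9
Reactants: 13 11-O-triethylsilylcryptomeridiol; 17 iodonium tosylate
Product: 19 4α-(2-bromo-4-chlorophenoxy)-11-(triethylsilyloxy)eudesmane, via sodium alkoxide 18 (not isolated)
Conditions: NaH, toluene, rt; then 17, rt → 40 °C
Reagents that add atoms: iodonium tosylate (17), COc1cc(OC)c([I+]c2ccc(Cl)cc2Br)c(OC)c1.Cc1ccc(S(=O)(=O)[O-])cc1
Why: Metal-free O-arylation of a tertiary alkoxide with a diaryliodonium salt (ligand coupling at iodine(III)): the electron-poor, ortho-substituted 2-bromo-4-chlorophenyl group is transferred in preference to the trimethoxyphenyl group, and C4 keeps its configuration because only the O–H bond changes.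

Step 10
Reactants: 19 bromo-chloro aryl ether; 20 (5-chloro-2-hydroxyphenyl)boronic acid
Product: 21 4α-[(5,5'-dichloro-2'-hydroxybiphenyl-2-yl)oxy]-11-(triethylsilyloxy)eudesmane
Conditions: Pd(dppf)Cl2 (5 mol %), K2CO3, dioxane/H2O, 85 °C
Reagents that add atoms: (5-chloro-2-hydroxyphenyl)boronic acid (20), OB(O)c1cc(Cl)ccc1O
Why: Suzuki–Miyaura coupling: Pd(dppf) inserts into the C–Br bond much faster than into either C–Cl bond, and the free ortho-hydroxyl of the boronic acid is tolerated under carbonate.

Step 11
Reactants: 21 dichlorobiaryl ether; 22 allylboronic acid pinacol ester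
Product: 23 11-O-triethylsilyl-eudesmagnolol
Conditions: 22 (4 equiv), XPhos Pd G3 (8 mol %), K3PO4, THF/H2O, 60 °C
Reagents that add atoms: allylboronic acid pinacol ester (22), C=CCB1OC(C)(C)C(C)(C)O1
Why: Suzuki–Miyaura allylation of both aryl chlorides with a bulky biarylphosphine palladacycle, which activates electron-rich chloroarenes (the chlorophenol ring included) under mild base, so the allyl groups should not isomerise.

Step 12
Reactants: 23 11-O-triethylsilyl-eudesmagnolol
Product: 24 eudesmagnolol
Conditions: TBAF, THF, rt → 40 °C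
Reagents that add atoms: none
Why: Fluoride cleaves the tertiary triethylsilyl ether under basic conditions that spare the acid-labile tertiary alkyl aryl ether and the allyl groups.

**Compound list**

1 | (R)-(+)-α-terpineol, 2-[(1R)-4-methylcyclohex-3-en-1-yl]propan-2-ol | CC1=CC[C@H](C(C)(C)O)CC1 | starting material
2 | (R)-α-terpineol triethylsilyl ether | CC1=CC[C@H](C(C)(C)O[Si](CC)(CC)CC)CC1 | intermediate
3 | trichloroacetyl chloride | ClC(Cl)(Cl)C(Cl)=O | starting material
4 | dichloroketene | ClC(Cl)=C=O | intermediate
5 | 8,8-dichloro-1-methyl-4-[2-(triethylsilyloxy)propan-2-yl]bicyclo[4.2.0]octan-7-one, cis-fused; eudesmane C1 (CCl2) and C4 (C=O) α, C10 methyl and H-5 β, C7 side chain β | C[C@@]12CC[C@@H](C(C)(C)O[Si](CC)(CC)CC)C[C@@H]1C(=O)C2(Cl)Cl | intermediate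
6 | 1-methyl-4-[2-(triethylsilyloxy)propan-2-yl]bicyclo[4.2.0]octan-7-one, same configuration as 5 | C[C@@]12CC[C@@H](C(C)(C)O[Si](CC)(CC)CC)C[C@@H]1C(=O)C2 | intermediate
7 | ethylene | C=C | starting material
8 | N-(3-methylpyridin-2-yl) ketimine of 6 | C[C@@]12CC[C@@H](C(C)(C)O[Si](CC)(CC)CC)C[C@@H]1C(=Nc1ncccc1C)C2 | intermediate
9 | 11-(triethylsilyloxy)-15-nor-5β-eudesman-4-one, cis-fused (H-5 and C10 methyl both β) | C[C@@]12CC[C@@H](C(C)(C)O[Si](CC)(CC)CC)C[C@@H]1C(=O)CCC2 | intermediate
10 | 11-(triethylsilyloxy)-15-nor-5α-eudesman-4-one, trans-fused (H-5 α, C10 methyl β) | C[C@@]12CC[C@@H](C(C)(C)O[Si](CC)(CC)CC)C[C@H]1C(=O)CCC2 | intermediate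
11 | β-eudesmol triethylsilyl ether, 11-(triethylsilyloxy)eudesm-4(15)-ene | C=C1CCC[C@]2(C)CC[C@@H](C(C)(C)O[Si](CC)(CC)CC)C[C@@H]12 | intermediate
12 | 4α,15-epoxy-11-(triethylsilyloxy)eudesmane (epoxide oxygen α, C15 β) | C1O[C@@]12CCC[C@]3(C)CC[C@@H](C(C)(C)O[Si](CC)(CC)CC)C[C@H]32 | intermediate
13 | 11-O-triethylsilylcryptomeridiol, 11-(triethylsilyloxy)eudesman-4α-ol (4β-methyl) | O[C@]1(C)CCC[C@]2(C)CC[C@@H](C(C)(C)O[Si](CC)(CC)CC)C[C@H]21 | intermediate
14 | 2-bromo-4-chloro-1-iodobenzene | Clc1ccc(I)c(Br)c1 | starting material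
15 | 1,3,5-trimethoxybenzene | COc1cc(OC)cc(OC)c1 | starting material
16 | 2-bromo-4-chloro-1-[hydroxy(tosyloxy)iodo]benzene | Cc1ccc(S(=O)(=O)OI(O)c2ccc(Cl)cc2Br)cc1 | intermediate
17 | (2-bromo-4-chlorophenyl)(2,4,6-trimethoxyphenyl)iodonium tosylate | COc1cc(OC)c([I+]c2ccc(Cl)cc2Br)c(OC)c1.Cc1ccc(S(=O)(=O)[O-])cc1 | intermediate
18 | sodium alkoxide of 13 | [Na+].[O-][C@]1(C)CCC[C@]2(C)CC[C@@H](C(C)(C)O[Si](CC)(CC)CC)C[C@H]21 | intermediate
19 | 4α-(2-bromo-4-chlorophenoxy)-11-(triethylsilyloxy)eudesmane | Clc1ccc(O[C@]2(C)CCC[C@]3(C)CC[C@@H](C(C)(C)O[Si](CC)(CC)CC)C[C@H]32)c(Br)c1 | intermediate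
20 | (5-chloro-2-hydroxyphenyl)boronic acid | OB(O)c1cc(Cl)ccc1O | starting material
21 | 4α-[(5,5'-dichloro-2'-hydroxybiphenyl-2-yl)oxy]-11-(triethylsilyloxy)eudesmane | Oc1ccc(Cl)cc1-c1cc(Cl)ccc1O[C@]1(C)CCC[C@]2(C)CC[C@@H](C(C)(C)O[Si](CC)(CC)CC)C[C@H]21 | intermediate
22 | allylboronic acid pinacol ester | C=CCB1OC(C)(C)C(C)(C)O1 | starting material
23 | 11-O-triethylsilyl-eudesmagnolol | C=CCc1ccc(O)c(-c2cc(CC=C)ccc2O[C@]2(C)CCC[C@]3(C)CC[C@@H](C(C)(C)O[Si](CC)(CC)CC)C[C@H]32)c1 | intermediate
24 | eudesmagnolol | C=CCc1ccc(O)c(-c2cc(CC=C)ccc2O[C@]2(C)CCC[C@]3(C)CC[C@@H](C(C)(C)O)C[C@H]32)c1 | target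

**Count**

Total steps: 12. Longest linear sequence: 11 (steps 1–7 and 9–12); step 8 is a one-step side branch.

**Steps most likely to fail, with fallbacks**

1. Step 4 (key step). The rhodacycle may lose the race to intermolecular ethylene capture and instead ring-contract by decarbonylation-type pathways, the ethylene-inserted seven-membered rhodacycle may undergo β-hydride elimination to ring-opened products, or C–C activation may occur on the C4–C5 side. The fallback sets out from 6 and installs the two carbons stepwise. Kinetic enolisation toward the C1 methylene (LDA, THF, −78 °C) and Michael addition to phenyl vinyl sulfoxide would give the 2-(phenylsulfinyl)ethyl ketone F1. Sulfoxide syn-elimination in hot toluene over CaCO3 would give the 2-vinylcyclobutanone F2. Its 1,3-acyl shift (continued heating, or direct irradiation near 300 nm) would enlarge the ring to the cis-fused cyclohex-3-enone F3 (C1=C2 alkene, C4 ketone). Hydrogenation (H2, Pd/C, EtOAc) would give 9, and the NaOMe equilibration of step 4 brings the fallback back to the route at 10.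

2. Step 2. The ketene may discriminate poorly between the two faces of the ring alkene, which would give the C5/C10-epimeric cyclobutanone series alongside 5; zinc chloride may also erode the silyl ether. The fallback sets out from 2 and replaces substrate control by reagent control. The keteniminium salt from N-acetyl-(2R,5R)-2,5-dimethylpyrrolidine (Tf2O, 2,4,6-collidine, ClCH2CH2Cl, reflux; the antipodal auxiliary if the sense of induction proves opposite) would add [2+2] with the same regiochemistry to give the cyclobutaniminium triflate F4. Hydrolysis with aqueous NaHCO3 then brings the fallback back to the route at 6, without the dechlorination step.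

3. Step 9. Ligand coupling at the hindered tertiary alkoxide may be slow, so that base-induced aryne formation from the iodonium salt (giving regioisomeric ethers) or transfer of the wrong aryl group competes. The fallback sets out from 13 and uses nucleophilic aromatic substitution. The potassium alkoxide (KHMDS, THF, 0 °C) and 2-bromo-1-fluoro-4-nitrobenzene would give the nitroaryl ether F5. Reduction with Fe/NH4Cl in EtOH/H2O would give the aniline F6. Non-aqueous Sandmeyer chlorination (t-BuONO, CuCl2, MeCN) then brings the fallback back to the route at 19.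

**Further compounds**

F1 | step 4 | 8-[2-(phenylsulfinyl)ethyl] derivative of cyclobutanone 6 (eudesmane C1 substituted; mixture at C1 and sulfur) | C[C@@]12CC[C@@H](C(C)(C)O[Si](CC)(CC)CC)C[C@@H]1C(=O)C2CCS(=O)c1ccccc1
F2 | step 4 | 8-vinyl derivative of cyclobutanone 6 (2-vinylcyclobutanone) | C[C@@]12CC[C@@H](C(C)(C)O[Si](CC)(CC)CC)C[C@@H]1C(=O)C2C=C
F3 | step 4 | cis-fused 11-(triethylsilyloxy)-15-nor-5β-eudesm-1-en-4-one | C[C@@]12CC[C@@H](C(C)(C)O[Si](CC)(CC)CC)C[C@@H]1C(=O)CC=C2
F4 | step 2 | cyclobutaniminium triflate of 6 with (2R,5R)-2,5-dimethylpyrrolidine | C[C@@]12CC[C@@H](C(C)(C)O[Si](CC)(CC)CC)C[C@@H]1C(=[N+]1[C@H](C)CC[C@H]1C)C2.[O-]S(=O)(=O)C(F)(F)F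
F5 | step 9 | 4α-(2-bromo-4-nitrophenoxy)-11-(triethylsilyloxy)eudesmane | [O-][N+](=O)c1ccc(O[C@]2(C)CCC[C@]3(C)CC[C@@H](C(C)(C)O[Si](CC)(CC)CC)C[C@H]32)c(Br)c1
F6 | step 9 | 4α-(4-amino-2-bromophenoxy)-11-(triethylsilyloxy)eudesmane | Nc1ccc(O[C@]2(C)CCC[C@]3(C)CC[C@@H](C(C)(C)O[Si](CC)(CC)CC)C[C@H]32)c(Br)c1
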